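**Retrosynthetic overview**
1. Target 32 ⇐ removal of three MOM ethers from chalcone 31 ⇐ Claisen–Schmidt (crossed aldol) condensation of chromanyl methyl ketone 27 with 2,4-bis(methoxymethoxy)benzaldehyde 29; this forms the Cα–Cβ bond of the enone and joins the two halves.
2. Ketone 27 ⇐ phenol-directed ortho-formylation of 5-hydroxychromane 22 (fixes C6 regiochemistry), then MeMgBr and oxidation.
3. Only one ring is built, the dihydropyran ring of the chromane, by Pd-catalysed intramolecular aryl C–O coupling of bromo tertiary alcohol 20; both benzene rings are bought.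
4. Alcohol 20 ⇐ methyl ester + 2 MeMgBr; the C3 stereocentre ⇐ Evans prenylation of the N-(3-arylpropanoyl)-(S)-4-benzyloxazolidinone 12.
5. Imide 12 ⇐ 2-bromo-4-methoxy-6-(methoxymethoxy)benzaldehyde 5 (Meldrum's acid homologation) ⇐ 1-bromo-3,5-dimethoxybenzene 1.

Assumption: the single stereocentre is C3 of the chromane and is (S), and the enone is (E), as read from the SMILES.

**Route**

Step 1
Reactants: 1 1-bromo-3,5-dimethoxybenzene
Product: 3 2-bromo-4,6-dimethoxybenzaldehyde, via aryl iminium salt 2 (not isolated)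
Conditions: POCl3, DMF, 0 → 90 °C; then H2O
Reagents that add atoms: N,N-dimethylformamide CN(C)C=O; water O
Why: Vilsmeier–Haack formylation, in which the chloroiminium ion attacks the position para to one methoxy and ortho to the other (the site between the two methoxy groups is more hindered) and the iminium 2 is hydrolysed on work-up.

Step 2
Reactants: 3 2-bromo-4,6-dimethoxybenzaldehyde
Product: 4 2-bromo-6-hydroxy-4-methoxybenzaldehyde
Conditions: BCl3 (1.2 equiv), CH2Cl2, −78 → 0 °C; then H2O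
Reagents that add atoms: none
Why: Chelation-controlled Lewis acid ether cleavage, in which BCl3 bound to the aldehyde oxygen removes only the ortho methyl group and leaves the para methoxy intact.

Step 3
Reactants: 4 2-bromo-6-hydroxy-4-methoxybenzaldehyde
Product: 5 2-bromo-4-methoxy-6-(methoxymethoxy)benzaldehyde
Conditions: NaH, MOMCl, DMF, 0 °C → rt
Reagents that add atoms: chloromethyl methyl ether COCCl
Why: Williamson-type O-alkylation of the sodium phenoxide installs an acetal protecting group that is stable to all the basic and organometallic steps ahead.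

Step 4
Reactants: 5 2-bromo-4-methoxy-6-(methoxymethoxy)benzaldehyde; 6 Meldrum's acid (2,2-dimethyl-1,3-dioxane-4,6-dione)
Product: 8 5-{[2-bromo-4-methoxy-6-(methoxymethoxy)phenyl]methyl}-2,2-dimethyl-1,3-dioxane-4,6-dione, via arylidene Meldrum's acid 7 (not isolated)
Conditions: L-proline (20 mol %), Hantzsch ester (1.1 equiv), EtOH, rt
Reagents that add atoms: none
Why: Knoevenagel condensation to arylidene 7 followed by in situ conjugate transfer hydrogenation from the Hantzsch ester (organocatalytic reductive alkylation) adds the side-chain carbons without touching the aryl bromide.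

Step 5
Reactants: 8 5-{[2-bromo-4-methoxy-6-(methoxymethoxy)phenyl]methyl}-2,2-dimethyl-1,3-dioxane-4,6-dione
Product: 9 3-[2-bromo-4-methoxy-6-(methoxymethoxy)phenyl]propanoic acid
Conditions: pyridine/H2O 10:1, 100 °C
Reagents that add atoms: water O
Why: Hydrolytic opening of the Meldrum's acid ring and decarboxylation of the resulting malonic acid proceed under mildly basic conditions that spare the MOM ether.

Step 6
Reactants: 9 3-[2-bromo-4-methoxy-6-(methoxymethoxy)phenyl]propanoic acid; 10 (4S)-4-benzyl-1,3-oxazolidin-2-one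
Product: 12 (4S)-4-benzyl-3-{3-[2-bromo-4-methoxy-6-(methoxymethoxy)phenyl]propanoyl}-1,3-oxazolidin-2-one, via mixed pivalic anhydride 11 (not isolated)
Conditions: PivCl, Et3N, THF, −20 °C; then 10, LiCl, −20 °C → rt
Reagents that add atoms: none
Why: N-acylation of the oxazolidinone through the mixed pivalic anhydride, with attack at the less hindered carbonyl of 11.

Step 7
Reactants: 12 (4S)-4-benzyl-3-{3-[2-bromo-4-methoxy-6-(methoxymethoxy)phenyl]propanoyl}-1,3-oxazolidin-2-one; 13 1-bromo-3-methylbut-2-ene (prenyl bromide)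
Product: 15 (4S)-4-benzyl-3-[(2S)-2-{[2-bromo-4-methoxy-6-(methoxymethoxy)phenyl]methyl}-5-methylhex-4-enoyl]-1,3-oxazolidin-2-one, via sodium Z-enolate 14 (not isolated)
Conditions: NaN(SiMe3)2 (1.1 equiv), THF, −78 °C; then 13 (3 equiv), −78 → −40 °C
Reagents that add atoms: none
Why: Evans asymmetric alkylation, in which the chelated sodium Z-enolate is prenylated on the face opposite the benzyl group of the (S)-auxiliary, setting the new centre as (S) (dr typically above 95:5, minor isomer removed by chromatography).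

Step 8
Reactants: 15 (4S)-4-benzyl-3-[(2S)-2-{[2-bromo-4-methoxy-6-(methoxymethoxy)phenyl]methyl}-5-methylhex-4-enoyl]-1,3-oxazolidin-2-one
Product: 17 (2S)-2-{[2-bromo-4-methoxy-6-(methoxymethoxy)phenyl]methyl}-5-methylhex-4-enoic acid, via lithium peroxycarboxylate 16 (not isolated)
Conditions: LiOH·H2O, 30% H2O2, THF/H2O 3:1, 0 °C; then aq. Na2SO3; then cold 1 M HCl to pH 3
Reagents that add atoms: hydrogen peroxide OO
Why: Hydroperoxide-mediated cleavage of the imide at the exocyclic acyl carbonyl, then sulfite reduction of the peracid, gives the acid without epimerisation.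

Step 9
Reactants: 17 (2S)-2-{[2-bromo-4-methoxy-6-(methoxymethoxy)phenyl]methyl}-5-methylhex-4-enoic acid
Product: 18 methyl (2S)-2-{[2-bromo-4-methoxy-6-(methoxymethoxy)phenyl]methyl}-5-methylhex-4-enoate
Conditions: MeI, K2CO3, DMF, rt
Reagents that add atoms: iodomethane CI
Why: SN2 O-methylation of the carboxylate under conditions too mild to epimerise the alpha centre.

Step 10
Reactants: 18 methyl (2S)-2-{[2-bromo-4-methoxy-6-(methoxymethoxy)phenyl]methyl}-5-methylhex-4-enoate
Product: 20 (3S)-3-{[2-bromo-4-methoxy-6-(methoxymethoxy)phenyl]methyl}-2,6-dimethylhept-5-en-2-ol, via methyl ketone 19 (not isolated)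
Conditions: MeMgBr (4 equiv), anhydrous CeCl3 (4 equiv), THF, −78 → 0 °C; aq. NH4Cl
Reagents that add atoms: methylmagnesium bromide C[Mg]Br
Why: Double Grignard addition to the ester via ketone 19, with CeCl3 suppressing enolisation so that the adjacent stereocentre is retained and the aryl bromide is untouched.

Step 11
Reactants: 20 (3S)-3-{[2-bromo-4-methoxy-6-(methoxymethoxy)phenyl]methyl}-2,6-dimethylhept-5-en-2-ol
Product: 21 (3S)-7-methoxy-5-(methoxymethoxy)-2,2-dimethyl-3-(3-methylbut-2-en-1-yl)chromane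
Conditions: Pd(OAc)2 (5 mol %), 2-(di-tert-butylphosphino)-1,1'-binaphthyl (6 mol %), Cs2CO3, toluene, 80 °C
Reagents that add atoms: none
Why: Intramolecular Buchwald-type palladium-catalysed aryl C–O coupling closes the chromane ring, a tertiary alkoxide being well suited because it cannot undergo beta-hydride elimination, and the stereocentre is not involved.

Step 12
Reactants: 21 (3S)-7-methoxy-5-(methoxymethoxy)-2,2-dimethyl-3-(3-methylbut-2-en-1-yl)chromane
Product: 22 (3S)-7-methoxy-2,2-dimethyl-3-(3-methylbut-2-en-1-yl)chroman-5-ol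
Conditions: 1.25 M HCl in MeOH, rt → 40 °C
Reagents that add atoms: none
Why: Acid-catalysed acetal exchange transfers the MOM group to methanol under conditions mild enough for the prenyl alkene and the tertiary chromane ether.

Step 13
Reactants: 22 (3S)-7-methoxy-2,2-dimethyl-3-(3-methylbut-2-en-1-yl)chroman-5-ol
Product: 24 (3S)-5-hydroxy-7-methoxy-2,2-dimethyl-3-(3-methylbut-2-en-1-yl)chromane-6-carbaldehyde, via salicyl alcohol 23 (not isolated)
Conditions: anhydrous MgCl2 (3 equiv), Et3N (4 equiv), paraformaldehyde (7 equiv), MeCN, reflux; then 1 M HCl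
Reagents that add atoms: paraformaldehyde (formaldehyde) C=O
Why: Magnesium phenoxide-directed ortho-formylation (Casnati–Skattebøl) delivers formaldehyde only ortho to the phenol, and since C6 is the only free ortho position the regiochemistry is unambiguous, with salicyl alcohol 23 oxidised in situ by a second formaldehyde.

Step 14
Reactants: 24 (3S)-5-hydroxy-7-methoxy-2,2-dimethyl-3-(3-methylbut-2-en-1-yl)chromane-6-carbaldehyde
Product: 25 (3S)-7-methoxy-5-(methoxymethoxy)-2,2-dimethyl-3-(3-methylbut-2-en-1-yl)chromane-6-carbaldehyde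
Conditions: NaH, MOMCl, DMF, 0 °C → rt
Reagents that add atoms: chloromethyl methyl ether COCCl
Why: Williamson-type O-alkylation of the hydrogen-bonded phenol via its sodium salt masks it for the Grignard, oxidation and aldol steps.

Step 15
Reactants: 25 (3S)-7-methoxy-5-(methoxymethoxy)-2,2-dimethyl-3-(3-methylbut-2-en-1-yl)chromane-6-carbaldehyde
Product: 26 1-[(3S)-7-methoxy-5-(methoxymethoxy)-2,2-dimethyl-3-(3-methylbut-2-en-1-yl)chroman-6-yl]ethan-1-ol (mixture of carbinol epimers)
Conditions: MeMgBr (1.5 equiv), THF, 0 °C; aq. NH4Cl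
Reagents that add atoms: methylmagnesium bromide C[Mg]Br
Why: Grignard 1,2-addition to the aldehyde, the new carbinol centre forming as an inconsequential epimer mixture because it is oxidised in the next step.

Step 16
Reactants: 26 1-[(3S)-7-methoxy-5-(methoxymethoxy)-2,2-dimethyl-3-(3-methylbut-2-en-1-yl)chroman-6-yl]ethan-1-ol
Product: 27 1-[(3S)-7-methoxy-5-(methoxymethoxy)-2,2-dimethyl-3-(3-methylbut-2-en-1-yl)chroman-6-yl]ethan-1-one
Conditions: Dess–Martin periodinane, CH2Cl2, 0 °C → rt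
Reagents that add atoms: none
Why: Dess–Martin oxidation converts the hindered secondary benzylic alcohol into the methyl ketone under near-neutral conditions compatible with the MOM ether and the prenyl alkene.

Step 17
Reactants: 28 2,4-dihydroxybenzaldehyde
Product: 29 2,4-bis(methoxymethoxy)benzaldehyde
Conditions: NaH (2.5 equiv), MOMCl (2.5 equiv), DMF, 0 °C → rt
Reagents that add atoms: chloromethyl methyl ether COCCl
Why: Double Williamson-type O-alkylation protects both phenols so that the aldehyde stays electrophilic under the strongly basic aldol conditions.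

Step 18
Reactants: 27 1-[(3S)-7-methoxy-5-(methoxymethoxy)-2,2-dimethyl-3-(3-methylbut-2-en-1-yl)chroman-6-yl]ethan-1-one; 29 2,4-bis(methoxymethoxy)benzaldehyde
Product: 31 (2E)-3-[2,4-bis(methoxymethoxy)phenyl]-1-[(3S)-7-methoxy-5-(methoxymethoxy)-2,2-dimethyl-3-(3-methylbut-2-en-1-yl)chroman-6-yl]prop-2-en-1-one, via aldol adduct 30 (not isolated)
Conditions: KOH (10 equiv), EtOH/H2O, rt, 24–48 h
Reagents that add atoms: none
Why: Claisen–Schmidt (crossed aldol) condensation, in which the potassium enolate of methyl ketone 27 adds to the non-enolisable aldehyde 29 and aldol 30 dehydrates by E1cB to the thermodynamically favoured E-enone.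

Step 19
Reactants: 31 (2E)-3-[2,4-bis(methoxymethoxy)phenyl]-1-[(3S)-7-methoxy-5-(methoxymethoxy)-2,2-dimethyl-3-(3-methylbut-2-en-1-yl)chroman-6-yl]prop-2-en-1-one
Product: 32 (2E)-3-(2,4-dihydroxyphenyl)-1-[(3S)-5-hydroxy-7-methoxy-2,2-dimethyl-3-(3-methylbut-2-en-1-yl)chroman-6-yl]prop-2-en-1-one (target)
Conditions: 3 M aq. HCl/MeOH 1:5, rt → 40 °C
Reagents that add atoms: none
Why: Acid-catalysed acetal exchange removes all three MOM groups near room temperature, which limits flavanone formation and prenyl hydration and leaves the (S) centre and the E-alkene untouched.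

**Compound list**
1 | 1-bromo-3,5-dimethoxybenzene | COc1cc(Br)cc(OC)c1 | starting material
2 | [(2-bromo-4,6-dimethoxyphenyl)methylidene]dimethyliminium dichlorophosphate (formed in the flask) | COc1cc(OC)c(C=[N+](C)C)c(Br)c1.[O-]P(=O)(Cl)Cl | intermediate
3 | 2-bromo-4,6-dimethoxybenzaldehyde | COc1cc(OC)c(C=O)c(Br)c1 | intermediate
4 | 2-bromo-6-hydroxy-4-methoxybenzaldehyde | COc1cc(O)c(C=O)c(Br)c1 | intermediate
5 | 2-bromo-4-methoxy-6-(methoxymethoxy)benzaldehyde | COCOc1cc(OC)cc(Br)c1C=O | intermediate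
6 | Meldrum's acid (2,2-dimethyl-1,3-dioxane-4,6-dione) | CC1(C)OC(=O)CC(=O)O1 | starting material
7 | 5-{[2-bromo-4-methoxy-6-(methoxymethoxy)phenyl]methylidene}-2,2-dimethyl-1,3-dioxane-4,6-dione (formed in the flask) | COCOc1cc(OC)cc(Br)c1C=C1C(=O)OC(C)(C)OC1=O | intermediate
8 | 5-{[2-bromo-4-methoxy-6-(methoxymethoxy)phenyl]methyl}-2,2-dimethyl-1,3-dioxane-4,6-dione | COCOc1cc(OC)cc(Br)c1CC1C(=O)OC(C)(C)OC1=O | intermediate
9 | 3-[2-bromo-4-methoxy-6-(methoxymethoxy)phenyl]propanoic acid | COCOc1cc(OC)cc(Br)c1CCC(=O)O | intermediate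
10 | (4S)-4-benzyl-1,3-oxazolidin-2-one | O=C1N[C@@H](Cc2ccccc2)CO1 | starting material
11 | 3-[2-bromo-4-methoxy-6-(methoxymethoxy)phenyl]propanoic pivalic anhydride (formed in the flask) | COCOc1cc(OC)cc(Br)c1CCC(=O)OC(=O)C(C)(C)C | intermediate
12 | (4S)-4-benzyl-3-{3-[2-bromo-4-methoxy-6-(methoxymethoxy)phenyl]propanoyl}-1,3-oxazolidin-2-one | COCOc1cc(OC)cc(Br)c1CCC(=O)N1[C@@H](Cc2ccccc2)COC1=O | intermediate
13 | 1-bromo-3-methylbut-2-ene (prenyl bromide) | CC(C)=CCBr | starting material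
14 | sodium (Z)-enolate of 12 (formed in the flask) | COCOc1cc(OC)cc(Br)c1C/C=C(\[O-])N1[C@@H](Cc2ccccc2)COC1=O.[Na+] | intermediate
15 | (4S)-4-benzyl-3-[(2S)-2-{[2-bromo-4-methoxy-6-(methoxymethoxy)phenyl]methyl}-5-methylhex-4-enoyl]-1,3-oxazolidin-2-one | COCOc1cc(OC)cc(Br)c1C[C@H](CC=C(C)C)C(=O)N1[C@@H](Cc2ccccc2)COC1=O | intermediate
16 | lithium (2S)-2-{[2-bromo-4-methoxy-6-(methoxymethoxy)phenyl]methyl}-5-methylhex-4-eneperoxoate (formed in the flask) | COCOc1cc(OC)cc(Br)c1C[C@H](CC=C(C)C)C(=O)O[O-].[Li+] | intermediate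
17 | (2S)-2-{[2-bromo-4-methoxy-6-(methoxymethoxy)phenyl]methyl}-5-methylhex-4-enoic acid | COCOc1cc(OC)cc(Br)c1C[C@H](CC=C(C)C)C(=O)O | intermediate
18 | methyl (2S)-2-{[2-bromo-4-methoxy-6-(methoxymethoxy)phenyl]methyl}-5-methylhex-4-enoate | COCOc1cc(OC)cc(Br)c1C[C@H](CC=C(C)C)C(=O)OC | intermediate
19 | (3S)-3-{[2-bromo-4-methoxy-6-(methoxymethoxy)phenyl]methyl}-6-methylhept-5-en-2-one (formed in the flask) | COCOc1cc(OC)cc(Br)c1C[C@H](CC=C(C)C)C(C)=O | intermediate
20 | (3S)-3-{[2-bromo-4-methoxy-6-(methoxymethoxy)phenyl]methyl}-2,6-dimethylhept-5-en-2-ol | COCOc1cc(OC)cc(Br)c1C[C@H](CC=C(C)C)C(C)(C)O | intermediate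
21 | (3S)-7-methoxy-5-(methoxymethoxy)-2,2-dimethyl-3-(3-methylbut-2-en-1-yl)chromane | COCOc1cc(OC)cc2c1C[C@H](CC=C(C)C)C(C)(C)O2 | intermediate
22 | (3S)-7-methoxy-2,2-dimethyl-3-(3-methylbut-2-en-1-yl)chroman-5-ol | Oc1cc(OC)cc2c1C[C@H](CC=C(C)C)C(C)(C)O2 | intermediate
23 | (3S)-6-(hydroxymethyl)-7-methoxy-2,2-dimethyl-3-(3-methylbut-2-en-1-yl)chroman-5-ol (formed in the flask as its magnesium salt) | COc1cc2c(c(O)c1CO)C[C@H](CC=C(C)C)C(C)(C)O2 | intermediate
24 | (3S)-5-hydroxy-7-methoxy-2,2-dimethyl-3-(3-methylbut-2-en-1-yl)chromane-6-carbaldehyde | COc1cc2c(c(O)c1C=O)C[C@H](CC=C(C)C)C(C)(C)O2 | intermediate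
25 | (3S)-7-methoxy-5-(methoxymethoxy)-2,2-dimethyl-3-(3-methylbut-2-en-1-yl)chromane-6-carbaldehyde | COc1cc2c(c(OCOC)c1C=O)C[C@H](CC=C(C)C)C(C)(C)O2 | intermediate
26 | 1-[(3S)-7-methoxy-5-(methoxymethoxy)-2,2-dimethyl-3-(3-methylbut-2-en-1-yl)chroman-6-yl]ethan-1-ol (both carbinol epimers) | COc1cc2c(c(OCOC)c1C(C)O)C[C@H](CC=C(C)C)C(C)(C)O2 | intermediate
27 | 1-[(3S)-7-methoxy-5-(methoxymethoxy)-2,2-dimethyl-3-(3-methylbut-2-en-1-yl)chroman-6-yl]ethan-1-one | COc1cc2c(c(OCOC)c1C(C)=O)C[C@H](CC=C(C)C)C(C)(C)O2 | intermediate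
28 | 2,4-dihydroxybenzaldehyde | O=Cc1ccc(O)cc1O | starting material
29 | 2,4-bis(methoxymethoxy)benzaldehyde | COCOc1ccc(C=O)c(OCOC)c1 | intermediate
30 | 3-[2,4-bis(methoxymethoxy)phenyl]-3-hydroxy-1-[(3S)-7-methoxy-5-(methoxymethoxy)-2,2-dimethyl-3-(3-methylbut-2-en-1-yl)chroman-6-yl]propan-1-one (formed in the flask, both carbinol epimers) | COc1cc2c(c(OCOC)c1C(=O)CC(O)c1ccc(OCOC)cc1OCOC)C[C@H](CC=C(C)C)C(C)(C)O2 | intermediate
31 | (2E)-3-[2,4-bis(methoxymethoxy)phenyl]-1-[(3S)-7-methoxy-5-(methoxymethoxy)-2,2-dimethyl-3-(3-methylbut-2-en-1-yl)chroman-6-yl]prop-2-en-1-one | COc1cc2c(c(OCOC)c1C(=O)/C=C/c1ccc(OCOC)cc1OCOC)C[C@H](CC=C(C)C)C(C)(C)O2 | intermediate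
32 | (2E)-3-(2,4-dihydroxyphenyl)-1-[(3S)-5-hydroxy-7-methoxy-2,2-dimethyl-3-(3-methylbut-2-en-1-yl)chroman-6-yl]prop-2-en-1-one | COc1cc2c(c(O)c1C(=O)/C=C/c1ccc(O)cc1O)C[C@H](CC=C(C)C)C(C)(C)O2 | target

**Step count and risks**
Total steps: 19. Longest linear sequence: 18 steps (steps 1–16, then 18 and 19); step 17 is a one-step side branch.

Most likely to fail, first: step 11. The aryl–palladium intermediate may insert into the prenyl alkene (Heck pathway) or simply lose bromine instead of forming the C–O bond. The fallback sets out from 20 and replaces the metal-catalysed etherification by a phenol route. Bromine–lithium exchange (n-BuLi, 2.2 equiv, THF, −78 °C, the first equivalent deprotonating the alcohol) gives lithium (3S)-3-{[2-lithio-4-methoxy-6-(methoxymethoxy)phenyl]methyl}-2,6-dimethylhept-5-en-2-olate F1. Trapping with B(OMe)3 and hydrolysis gives {2-[(2S)-2-(2-hydroxypropan-2-yl)-5-methylhex-4-en-1-yl]-5-methoxy-3-(methoxymethoxy)phenyl}boronic acid F2. Oxidation with H2O2/NaOH gives 2-[(2S)-2-(2-hydroxypropan-2-yl)-5-methylhex-4-en-1-yl]-5-methoxy-3-(methoxymethoxy)phenol F3. Acid-catalysed cyclodehydration (cat. p-TsOH·H2O, toluene, 60 °C) then traps the tertiary cation with the ortho phenol in a six-membered ring, as in the natural cyclisation of lavandulyl phenols. The MOM ether is lost under the same conditions, and because the two ortho oxygens of the unmasked resorcinol are equivalent, either one closes to the same chromane. The fallback comes back to the route at 22. It carries its own risk: the cation sits next to the stereocentre, so a hydride shift could erode the configuration.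

Second: step 19. The free chalcone is acid-sensitive (flavanone closure through the 5-hydroxyl, addition to the prenyl alkene). The fallback sets out from 27 (with 28 as the aldehyde source) and avoids acid after the enone is formed. The MOM group of 27 is removed at the ketone stage (HCl/MeOH, rt) to give 1-[(3S)-5-hydroxy-7-methoxy-2,2-dimethyl-3-(3-methylbut-2-en-1-yl)chroman-6-yl]ethan-1-one F6. Aldehyde 28 is protected with allyl bromide/K2CO3 in acetone as 2,4-bis(prop-2-en-1-yloxy)benzaldehyde F7. Claisen–Schmidt condensation of the two (KOH, EtOH/H2O, rt) passes through the aldol 3-[2,4-bis(prop-2-en-1-yloxy)phenyl]-3-hydroxy-1-[(3S)-5-hydroxy-7-methoxy-2,2-dimethyl-3-(3-methylbut-2-en-1-yl)chroman-6-yl]propan-1-one F8 and gives (2E)-3-[2,4-bis(prop-2-en-1-yloxy)phenyl]-1-[(3S)-5-hydroxy-7-methoxy-2,2-dimethyl-3-(3-methylbut-2-en-1-yl)chroman-6-yl]prop-2-en-1-one F9. The allyl ethers are then removed under non-acidic conditions with Pd(PPh3)4 (zerovalent palladium), K2CO3 and MeOH at rt, which leaves the C-prenyl group alone. The fallback comes back to the route at 32.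

Third: step 18. The di-ortho-substituted ketone 27 is hindered, so the equilibrium aldol condensation may stall or be outrun by Cannizzaro loss of 29. The fallback sets out from 27 and makes the same bond by a directed, irreversible aldol. Deprotonation with LiN(SiMe3)2 (THF, −78 °C) gives lithium 1-[(3S)-7-methoxy-5-(methoxymethoxy)-2,2-dimethyl-3-(3-methylbut-2-en-1-yl)chroman-6-yl]ethen-1-olate F4. Addition of 29 at −78 °C gives aldol 30, isolated this time. MsCl/Et3N (CH2Cl2, 0 °C) converts 30 into 1-[2,4-bis(methoxymethoxy)phenyl]-3-[(3S)-7-methoxy-5-(methoxymethoxy)-2,2-dimethyl-3-(3-methylbut-2-en-1-yl)chroman-6-yl]-3-oxopropyl methanesulfonate F5. Elimination with DBU gives the E-enone, and the fallback comes back to the route at 31.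

**Further compounds**
F1 | step 11 | lithium (3S)-3-{[2-lithio-4-methoxy-6-(methoxymethoxy)phenyl]methyl}-2,6-dimethylhept-5-en-2-olate | COCOc1cc(OC)cc([Li])c1C[C@H](CC=C(C)C)C(C)(C)O[Li]
F2 | step 11 | {2-[(2S)-2-(2-hydroxypropan-2-yl)-5-methylhex-4-en-1-yl]-5-methoxy-3-(methoxymethoxy)phenyl}boronic acid | COCOc1cc(OC)cc(B(O)O)c1C[C@H](CC=C(C)C)C(C)(C)O
F3 | step 11 | 2-[(2S)-2-(2-hydroxypropan-2-yl)-5-methylhex-4-en-1-yl]-5-methoxy-3-(methoxymethoxy)phenol | COCOc1cc(OC)cc(O)c1C[C@H](CC=C(C)C)C(C)(C)O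
F4 | step 18 | lithium 1-[(3S)-7-methoxy-5-(methoxymethoxy)-2,2-dimethyl-3-(3-methylbut-2-en-1-yl)chroman-6-yl]ethen-1-olate | COc1cc2c(c(OCOC)c1C(=C)O[Li])C[C@H](CC=C(C)C)C(C)(C)O2
F5 | step 18 | 1-[2,4-bis(methoxymethoxy)phenyl]-3-[(3S)-7-methoxy-5-(methoxymethoxy)-2,2-dimethyl-3-(3-methylbut-2-en-1-yl)chroman-6-yl]-3-oxopropyl methanesulfonate | COc1cc2c(c(OCOC)c1C(=O)CC(OS(C)(=O)=O)c1ccc(OCOC)cc1OCOC)C[C@H](CC=C(C)C)C(C)(C)O2
F6 | step 19 | 1-[(3S)-5-hydroxy-7-methoxy-2,2-dimethyl-3-(3-methylbut-2-en-1-yl)chroman-6-yl]ethan-1-one | COc1cc2c(c(O)c1C(C)=O)C[C@H](CC=C(C)C)C(C)(C)O2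
F7 | step 19 | 2,4-bis(prop-2-en-1-yloxy)benzaldehyde | C=CCOc1ccc(C=O)c(OCC=C)c1
F8 | step 19 | 3-[2,4-bis(prop-2-en-1-yloxy)phenyl]-3-hydroxy-1-[(3S)-5-hydroxy-7-methoxy-2,2-dimethyl-3-(3-methylbut-2-en-1-yl)chroman-6-yl]propan-1-one | COc1cc2c(c(O)c1C(=O)CC(O)c1ccc(OCC=C)cc1OCC=C)C[C@H](CC=C(C)C)C(C)(C)O2
F9 | step 19 | (2E)-3-[2,4-bis(prop-2-en-1-yloxy)phenyl]-1-[(3S)-5-hydroxy-7-methoxy-2,2-dimethyl-3-(3-methylbut-2-en-1-yl)chroman-6-yl]prop-2-en-1-one | COc1cc2c(c(O)c1C(=O)/C=C/c1ccc(OCC=C)cc1OCC=C)C[C@H](CC=C(C)C)C(C)(C)O2
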